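**Retrosynthetic overview**

- The target is the tetraflavanoid fisetinidol (unit A)-(4α→6)-fisetinidol (unit B)-(4α→6)-catechin (unit C), with a further fisetinidol (unit D) bonded 4α→8 to unit C. The last operations are hydrogenolysis of sixteen benzyl ethers and, before it, oxidation of a C3–B bond on unit B with retention.
- The strategy rests on the pyran ring of unit B. Its C4 is bonded to C6 of the aromatic ring of unit C, and C6 of its own benzo ring holds C4 of unit A. Cutting C4–C4a, C3–C4 and O1–C2 gives three pieces: a C6 aldehyde of the catechin unit (unit D already on C8), a phenol carrying unit A para to its hydroxyl, and an (E)-styrylboronate that supplies C2 and C3.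
- Both large pieces come from one flavan C4 electrophile, a penta-O-benzyl flavan-3,4-diol made from (+)-taxifolin by 5-deoxygenation and reduction. Friedel–Crafts capture by resorcinol gives the phenol half. Capture by C8 of penta-O-benzylcatechin, then bromination and formylation at C6, gives the aldehyde half.
- Ring order: the pyran rings of units A, C and D come unchanged from the chiral pool. The pyran ring of unit B is the only ring built, in the key step, which also sets its C2, C3 and C4.

Key step: step 17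

Naming remark: "tetra-O-benzylfisetinidol-4α-yl" means the (2R,3S)-2,3-trans-3,4-trans-3,7-bis(benzyloxy)-2-[3,4-bis(benzyloxy)phenyl]chroman-4-yl group (4-substituent trans to the 3-oxygen, cis to the 2-aryl).

The phosphoric acid is defined as the enantiomer that shields the unwanted face of the quinone methide; one pilot run fixes this choice.

**Route**

Step 1
Reactants: 1 (+)-taxifolin, (2R,3R)-3,5,7,3',4'-pentahydroxyflavanone
Product: 2 (2R,3R)-7,3',4'-tri-O-benzyltaxifolin
Conditions: BnBr (3.2 equiv), K2CO3, DMF, 0 °C → rt, argon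
Reagents that add atoms: benzyl bromide, BrCc1ccccc1
Why: Williamson etherification in which carbonate ionises only the three unchelated phenols (the 5-OH is hydrogen-bonded to the C4 carbonyl and the 3-OH is an alcohol), and the mild temperature protects the base-sensitive C2 and C3 centres.

Step 2
Reactants: 2 (2R,3R)-7,3',4'-tri-O-benzyltaxifolin
Product: 3 (2R,3R)-7,3',4'-tri-O-benzyltaxifolin 5-O-trifluoromethanesulfonate
Conditions: PhNTf2, Et3N, DMAP (cat.), CH2Cl2, rt
Reagents that add atoms: N-phenylbis(trifluoromethanesulfonimide), O=S(=O)(N(c1ccccc1)S(=O)(=O)C(F)(F)F)C(F)(F)F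
Why: Phenol sulfonylation with a triflimide reagent, which transfers the triflyl group to the phenoxide but not to the secondary alcohol.

Step 3
Reactants: 3 (2R,3R)-7,3',4'-tri-O-benzyltaxifolin 5-O-trifluoromethanesulfonate
Product: 4 (2R,3R)-7,3',4'-tri-O-benzylfustin (the 5-deoxy flavanonol)
Conditions: Pd(OAc)2 (5 mol %), 1,3-bis(diphenylphosphino)propane, HCO2H, Et3N, DMF, 60 °C
Reagents that add atoms: none
Why: Palladium-catalysed formate reduction of an aryl triflate (oxidative addition to zerovalent palladium, decarboxylation to the hydride, reductive elimination), which is fast for a triflate ortho to a carbonyl and leaves benzyl ethers and the ketone untouched in homogeneous solution.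

Step 4
Reactants: 4 (2R,3R)-7,3',4'-tri-O-benzylfustin
Product: 5 (2R,3S,4R)-7-benzyloxy-2-[3,4-bis(benzyloxy)phenyl]chroman-3,4-diol (2,3-trans-3,4-trans)
Conditions: NaBH4, THF–EtOH, 0 °C
Reagents that add atoms: none
Why: Borohydride reduction of the aryl ketone, expected to give mainly the 3,4-trans diol; the C4 configuration does not matter because C4 is ionised later.

Step 5
Reactants: 5 (2R,3S,4R)-7-benzyloxy-2-[3,4-bis(benzyloxy)phenyl]chroman-3,4-diol
Product: 6 (2R,3S,4R)-3,4,7-tris(benzyloxy)-2-[3,4-bis(benzyloxy)phenyl]chroman (2,3-trans-3,4-trans)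
Conditions: NaH, BnBr, n-Bu4NI (cat.), DMF, 0 °C → rt
Reagents that add atoms: benzyl bromide, BrCc1ccccc1
Why: Williamson etherification of both secondary alkoxides; the benzylic 4-benzyloxy group is at the same time the leaving group for both later couplings.

Step 6
Reactants: 6 (2R,3S,4R)-3,4,7-tris(benzyloxy)-2-[3,4-bis(benzyloxy)phenyl]chroman; 7 resorcinol
Product: 8 4-(tetra-O-benzylfisetinidol-4α-yl)benzene-1,3-diol
Conditions: 7 (8 equiv), BF3·OEt2 (0.5 equiv), CH2Cl2–THF, −20 → 0 °C
Reagents that add atoms: none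
Why: Friedel–Crafts alkylation of a phenol by a flavan-4-yl cation (the biomimetic interflavanoid bond formation), in which BF3 ionises the C4–OBn bond to the 7-benzyloxy-stabilised benzylic cation, symmetric resorcinol attacks through its most nucleophilic carbon C4, and approach anti to the 3-benzyloxy group sets C4 as 3,4-trans (4α).

Step 7
Reactants: 8 4-(tetra-O-benzylfisetinidol-4α-yl)benzene-1,3-diol
Product: 9 2-(tetra-O-benzylfisetinidol-4α-yl)-5-(triisopropylsilyloxy)phenol
Conditions: i-Pr3SiCl (1.05 equiv), imidazole, DMF, 0 °C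
Reagents that add atoms: triisopropylsilyl chloride, CC(C)[Si](Cl)(C(C)C)C(C)C
Why: Silylation under steric control, since the bulky silyl chloride reaches the hydroxyl para to the flavanyl group while the hydroxyl ortho to it is shielded by the C4 substituent.

Step 8
Reactants: 9 2-(tetra-O-benzylfisetinidol-4α-yl)-5-(triisopropylsilyloxy)phenol
Product: 10 [3-benzyloxy-4-(tetra-O-benzylfisetinidol-4α-yl)phenoxy]triisopropylsilane
Conditions: BnBr, K2CO3, acetone, 50 °C
Reagents that add atoms: benzyl bromide, BrCc1ccccc1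
Why: Williamson etherification of the remaining hindered phenol; a triisopropylsilyl aryl ether withstands carbonate in an aprotic solvent.

Step 9
Reactants: 10 [3-benzyloxy-4-(tetra-O-benzylfisetinidol-4α-yl)phenoxy]triisopropylsilane
Product: 11 3-benzyloxy-4-(tetra-O-benzylfisetinidol-4α-yl)phenol
Conditions: n-Bu4NF, THF, 0 °C; aq NH4Cl
Reagents that add atoms: none
Why: Fluoride cleavage of the aryl silyl ether, driven by the Si–F bond, frees the hydroxyl para to unit A and touches no benzyl ether.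

Step 10
Reactants: 12 (+)-catechin
Product: 13 5,7,3',4'-tetra-O-benzylcatechin
Conditions: BnBr (4.4 equiv), K2CO3, DMF, −10 °C → rt
Reagents that add atoms: benzyl bromide, BrCc1ccccc1
Why: Williamson etherification of the four phenols only (carbonate does not ionise the 3-OH), with the low temperature suppressing C-benzylation and epimerisation at C2.

Step 11
Reactants: 13 5,7,3',4'-tetra-O-benzylcatechin
Product: 14 3,5,7,3',4'-penta-O-benzylcatechin
Conditions: NaH, BnBr, DMF, 0 °C → rt
Reagents that add atoms: benzyl bromide, BrCc1ccccc1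
Why: Williamson etherification of the secondary alkoxide, safe for C2 because no free phenol remains to open the pyran ring.

Step 12
Reactants: 14 3,5,7,3',4'-penta-O-benzylcatechin; 6 (2R,3S,4R)-3,4,7-tris(benzyloxy)-2-[3,4-bis(benzyloxy)phenyl]chroman
Product: 15 tetra-O-benzylfisetinidol-(4α→8)-penta-O-benzylcatechin
Conditions: 14 (3 equiv), TMSOTf (0.2 equiv), 4 Å MS, CH2Cl2, −78 → −40 °C; Et3N
Reagents that add atoms: none
Why: Lewis acid-catalysed Friedel–Crafts coupling of a flavan-4-yl cation with a benzylated catechin, in which C8 is the more nucleophilic free carbon of the tri-oxygenated ring, the excess of 14 outruns self-condensation of 6, and attack anti to the 3-benzyloxy group gives the 4α (3,4-trans) bond.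

Step 13
Reactants: 15 tetra-O-benzylfisetinidol-(4α→8)-penta-O-benzylcatechin
Product: 16 6-bromo derivative of 15 (bromine on C6 of the catechin unit)
Conditions: NBS (1.0 equiv), CH2Cl2, −40 °C
Reagents that add atoms: N-bromosuccinimide, O=C1CCC(=O)N1Br
Why: Electrophilic aromatic bromination, which should take the one free position (C6) of the tri-oxygenated ring of unit C because that ring is far more electron-rich than the di-oxygenated ring of unit D and the catechol ether rings.

Step 14
Reactants: 16 6-bromo derivative of 15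
Product: 17 6-formyl-penta-O-benzylcatechin carrying the tetra-O-benzylfisetinidol-4α-yl group on C8
Conditions: n-BuLi (1.1 equiv), THF, −78 °C; DMF, −78 → 0 °C; aq NH4Cl
Reagents that add atoms: N,N-dimethylformamide, CN(C)C=O
Why: Bromine–lithium exchange followed by formylation of the aryllithium with DMF (Bouveault aldehyde synthesis); exchange at −78 °C is faster than deprotonation of the benzylic ether methylene groups.

Step 15
Reactants: 18 3,4-dihydroxybenzaldehyde
Product: 19 3,4-bis(benzyloxy)benzaldehyde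
Conditions: BnBr, K2CO3, DMF, rt
Reagents that add atoms: benzyl bromide, BrCc1ccccc1
Why: Williamson etherification of both phenols.

Step 16
Reactants: 19 3,4-bis(benzyloxy)benzaldehyde; 20 bis(4,4,5,5-tetramethyl-1,3,2-dioxaborolan-2-yl)methane
Product: 21 (E)-2-[3,4-bis(benzyloxy)phenyl]vinylboronic acid pinacol ester
Conditions: lithium 2,2,6,6-tetramethylpiperidide (from the amine and n-BuLi), THF, 0 °C; 19, −78 °C → rt; aq NH4Cl
Reagents that add atoms: none
Why: Boron–Wittig olefination, in which the α-boryl carbanion adds to the aldehyde and syn-elimination of the O–B unit from the less crowded adduct gives the (E)-alkenylboronate.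

Step 17
Reactants: 17 6-formyl-penta-O-benzylcatechin carrying unit D on C8; 11 3-benzyloxy-4-(tetra-O-benzylfisetinidol-4α-yl)phenol; 21 (E)-2-[3,4-bis(benzyloxy)phenyl]vinylboronic acid pinacol ester
Product: 24 hexadeca-O-benzyl tetraflavanoid with a pinacolboryl group on C3 of unit B (unit B 2,3-trans-3,4-trans), via o-hydroxybenzhydrol 22 (not isolated), via o-quinone methide 23 (not isolated)
Conditions: the appropriate enantiomer of 3,3'-bis(2,4,6-triisopropylphenyl)-1,1'-binaphthyl-2,2'-diyl hydrogen phosphate (10 mol %), 21 (4 equiv), 5 Å MS, toluene, 40 °C; 11 (1.1 equiv) added over 12 h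
Reagents that add atoms: none
Why: Proposed new method: the phosphoric acid activates aldehyde 17 for Friedel–Crafts ortho-hydroxyalkylation by phenol 11 (C4–C4a), the doubly aryl-stabilised benzhydrol 22 loses water to the (E)-o-quinone methide 23, and the boron-bearing carbon of 21 then bonds to the methide carbon (C3–C4) while the quinone methide oxygen closes on the benzylic carbon (O1–C2), which the 4-benzyloxy group and the adjacent C–B bond stabilise as it becomes cationic. The closest known reactions are the acid-catalysed three-component chroman synthesis from phenols, aldehydes and styrenes and the chiral phosphoric acid-catalysed [4+2] cycloaddition of o-quinone methides, made from o-hydroxybenzhydrols, with electron-rich styrenes; a β-borylstyrene as the two-carbon partner and pieces of this size are without precedent. The pyran ring of unit B, the one new ring, closes by an inverse-electron-demand hetero-[4+2] cycloaddition (if stepwise, Michael addition followed by 6-membered oxa-ring closure). C2 and C3 are related by the (E)-geometry of the alkene (2,3-trans), C4 is related to them by the aryl-endo approach to the (E)-quinone methide, which places all three substituents equatorial (3,4-trans, 2,4-cis), and the absolute sense is set by the chiral phosphate, which holds the quinone methide oxygen through its acidic O–H and the boronate through its phosphoryl oxygen, because the stereocentres of units A, C and D are too remote to steer. The step needs attack of the phenol through the carbon ortho to OH and para to OBn, ring closure instead of alkenyl transfer with loss of boron, and capture by the alkene instead of a second phenol. These are secured by unit A blocking the para position and, with its neighbouring benzyloxy group, crowding the other ortho carbon, by the slow ligand exchange of the pinacol ester, and by slow addition of 11 to an excess of 21.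

Step 18
Reactants: 24 hexadeca-O-benzyl tetraflavanoid with a pinacolboryl group on C3 of unit B
Product: 25 hexadeca-O-benzyl tetraflavanoid with a free 3-hydroxyl on unit B (2,3-trans-3,4-trans)
Conditions: NaBO3·4H2O (5 equiv), THF–H2O, rt
Reagents that add atoms: sodium perborate tetrahydrate, [Na+].[O-]OB=O.O.O.O.O
Why: Oxidation of the carbon–boron bond by 1,2-migration of C3 from boron to oxygen in the peroxyborate, which proceeds with retention and so gives the 3,4-trans alcohol; the mild perborate limits β-elimination of the ring aryloxide.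

Step 19
Reactants: 25 hexadeca-O-benzyl tetraflavanoid with a free 3-hydroxyl on unit B
Product: 26 fisetinidol-(4α→6)-fisetinidol-(4α→6)-[fisetinidol-(4α→8)]-catechin (CNP0263622.1)
Conditions: H2 (1 atm), Pd(OH)2 on carbon, THF–MeOH, rt
Reagents that add atoms: none
Why: Catalytic hydrogenolysis of the sixteen benzyl ethers; the C2–O1 and C4–aryl bonds of 4-arylflavan-3-ols are expected to survive these neutral conditions.

**Compound list**

1 | (+)-taxifolin, (2R,3R) | O=C1c2c(O)cc(O)cc2O[C@H](c2ccc(O)c(O)c2)[C@H]1O | starting material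
2 | (2R,3R)-7,3',4'-tri-O-benzyltaxifolin | O=C1c2c(O)cc(OCc3ccccc3)cc2O[C@H](c2ccc(OCc3ccccc3)c(OCc3ccccc3)c2)[C@H]1O | intermediate
3 | (2R,3R)-7,3',4'-tri-O-benzyltaxifolin 5-O-triflate | O=C1c2c(OS(=O)(=O)C(F)(F)F)cc(OCc3ccccc3)cc2O[C@H](c2ccc(OCc3ccccc3)c(OCc3ccccc3)c2)[C@H]1O | intermediate
4 | (2R,3R)-7,3',4'-tri-O-benzylfustin | O=C1c2ccc(OCc3ccccc3)cc2O[C@H](c2ccc(OCc3ccccc3)c(OCc3ccccc3)c2)[C@H]1O | intermediate
5 | (2R,3S,4R)-7-benzyloxy-2-[3,4-bis(benzyloxy)phenyl]chroman-3,4-diol | O[C@@H]1c2ccc(OCc3ccccc3)cc2O[C@H](c2ccc(OCc3ccccc3)c(OCc3ccccc3)c2)[C@H]1O | intermediate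
6 | 2,3-trans-3,4-trans-3,4,7-tris(benzyloxy)-2-[3,4-bis(benzyloxy)phenyl]chroman | c1ccccc1CO[C@@H]1c2ccc(OCc3ccccc3)cc2O[C@H](c2ccc(OCc3ccccc3)c(OCc3ccccc3)c2)[C@H]1OCc1ccccc1 | intermediate
7 | resorcinol | Oc1cccc(O)c1 | starting material
8 | 4-(tetra-O-benzylfisetinidol-4α-yl)benzene-1,3-diol | Oc1ccc(c(O)c1)[C@@H]1c2ccc(OCc3ccccc3)cc2O[C@H](c2ccc(OCc3ccccc3)c(OCc3ccccc3)c2)[C@H]1OCc1ccccc1 | intermediate
9 | 2-(tetra-O-benzylfisetinidol-4α-yl)-5-(triisopropylsilyloxy)phenol | CC(C)[Si](C(C)C)(C(C)C)Oc1ccc(c(O)c1)[C@@H]1c2ccc(OCc3ccccc3)cc2O[C@H](c2ccc(OCc3ccccc3)c(OCc3ccccc3)c2)[C@H]1OCc1ccccc1 | intermediate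
10 | [3-benzyloxy-4-(tetra-O-benzylfisetinidol-4α-yl)phenoxy]triisopropylsilane | CC(C)[Si](C(C)C)(C(C)C)Oc1ccc(c(OCc2ccccc2)c1)[C@@H]1c2ccc(OCc3ccccc3)cc2O[C@H](c2ccc(OCc3ccccc3)c(OCc3ccccc3)c2)[C@H]1OCc1ccccc1 | intermediate
11 | 3-benzyloxy-4-(tetra-O-benzylfisetinidol-4α-yl)phenol | Oc1ccc(c(OCc2ccccc2)c1)[C@@H]1c2ccc(OCc3ccccc3)cc2O[C@H](c2ccc(OCc3ccccc3)c(OCc3ccccc3)c2)[C@H]1OCc1ccccc1 | intermediate
12 | (+)-catechin | Oc1cc(O)c2c(c1)O[C@H](c1ccc(O)c(O)c1)[C@@H](O)C2 | starting material
13 | 5,7,3',4'-tetra-O-benzylcatechin | c1ccccc1COc1cc(OCc3ccccc3)c2c(c1)O[C@H](c1ccc(OCc3ccccc3)c(OCc3ccccc3)c1)[C@@H](O)C2 | intermediate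
14 | 3,5,7,3',4'-penta-O-benzylcatechin | c1ccccc1COc1cc(OCc3ccccc3)c2c(c1)O[C@H](c1ccc(OCc3ccccc3)c(OCc3ccccc3)c1)[C@@H](OCc1ccccc1)C2 | intermediate
15 | tetra-O-benzylfisetinidol-(4α→8)-penta-O-benzylcatechin | c1c(OCc9ccccc9)c2c(c([C@@H]3c4ccc(OCc9ccccc9)cc4O[C@H](c6ccc(OCc9ccccc9)c(OCc9ccccc9)c6)[C@H]3OCc9ccccc9)c1OCc9ccccc9)O[C@H](c6ccc(OCc9ccccc9)c(OCc9ccccc9)c6)[C@@H](OCc9ccccc9)C2 | intermediate
16 | 6-bromo derivative of 15 | Brc1c(OCc9ccccc9)c2c(c([C@@H]3c4ccc(OCc9ccccc9)cc4O[C@H](c6ccc(OCc9ccccc9)c(OCc9ccccc9)c6)[C@H]3OCc9ccccc9)c1OCc9ccccc9)O[C@H](c6ccc(OCc9ccccc9)c(OCc9ccccc9)c6)[C@@H](OCc9ccccc9)C2 | intermediate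
17 | 6-formyl-penta-O-benzylcatechin with tetra-O-benzylfisetinidol-4α-yl on C8 | O=Cc1c(OCc9ccccc9)c2c(c([C@@H]3c4ccc(OCc9ccccc9)cc4O[C@H](c6ccc(OCc9ccccc9)c(OCc9ccccc9)c6)[C@H]3OCc9ccccc9)c1OCc9ccccc9)O[C@H](c6ccc(OCc9ccccc9)c(OCc9ccccc9)c6)[C@@H](OCc9ccccc9)C2 | intermediate
18 | 3,4-dihydroxybenzaldehyde | O=Cc1ccc(O)c(O)c1 | starting material
19 | 3,4-bis(benzyloxy)benzaldehyde | O=Cc1ccc(OCc2ccccc2)c(OCc2ccccc2)c1 | intermediate
20 | bis(4,4,5,5-tetramethyl-1,3,2-dioxaborolan-2-yl)methane | CC1(C)OB(CB2OC(C)(C)C(C)(C)O2)OC1(C)C | starting material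
21 | (E)-2-[3,4-bis(benzyloxy)phenyl]vinylboronic acid pinacol ester | CC1(C)OB(/C=C/c2ccc(OCc3ccccc3)c(OCc3ccccc3)c2)OC1(C)C | intermediate
22 | o-hydroxybenzhydrol from 17 and 11 (carbinol carbon on C6 of unit C and on the phenol carbon ortho to OH; carbinol configuration undefined) | OC(c1c(OCc9ccccc9)c2c(c([C@@H]3c4ccc(OCc9ccccc9)cc4O[C@H](c6ccc(OCc9ccccc9)c(OCc9ccccc9)c6)[C@H]3OCc9ccccc9)c1OCc9ccccc9)O[C@H](c6ccc(OCc9ccccc9)c(OCc9ccccc9)c6)[C@@H](OCc9ccccc9)C2)c1cc([C@@H]3c4ccc(OCc9ccccc9)cc4O[C@H](c6ccc(OCc9ccccc9)c(OCc9ccccc9)c6)[C@H]3OCc9ccccc9)c(OCc9ccccc9)cc1O | intermediate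
23 | (E)-o-quinone methide from 22 | O=C1C=C(OCc9ccccc9)C([C@@H]3c4ccc(OCc9ccccc9)cc4O[C@H](c6ccc(OCc9ccccc9)c(OCc9ccccc9)c6)[C@H]3OCc9ccccc9)=C/C1=C\c1c(OCc9ccccc9)c2c(c([C@@H]3c4ccc(OCc9ccccc9)cc4O[C@H](c6ccc(OCc9ccccc9)c(OCc9ccccc9)c6)[C@H]3OCc9ccccc9)c1OCc9ccccc9)O[C@H](c6ccc(OCc9ccccc9)c(OCc9ccccc9)c6)[C@@H](OCc9ccccc9)C2 | intermediate
24 | hexadeca-O-benzyl tetraflavanoid with pinacolboryl on C3 of unit B | c1([C@@H]7c8cc([C@@H]3c4ccc(OCc9ccccc9)cc4O[C@H](c6ccc(OCc9ccccc9)c(OCc9ccccc9)c6)[C@H]3OCc9ccccc9)c(OCc9ccccc9)cc8O[C@H](c6ccc(OCc9ccccc9)c(OCc9ccccc9)c6)[C@H]7B5OC(C)(C)C(C)(C)O5)c(OCc9ccccc9)c2c(c([C@@H]3c4ccc(OCc9ccccc9)cc4O[C@H](c6ccc(OCc9ccccc9)c(OCc9ccccc9)c6)[C@H]3OCc9ccccc9)c1OCc9ccccc9)O[C@H](c6ccc(OCc9ccccc9)c(OCc9ccccc9)c6)[C@@H](OCc9ccccc9)C2 | intermediate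
25 | hexadeca-O-benzyl tetraflavanoid with free 3-hydroxyl on unit B | c1([C@@H]7c8cc([C@@H]3c4ccc(OCc9ccccc9)cc4O[C@H](c6ccc(OCc9ccccc9)c(OCc9ccccc9)c6)[C@H]3OCc9ccccc9)c(OCc9ccccc9)cc8O[C@H](c6ccc(OCc9ccccc9)c(OCc9ccccc9)c6)[C@H]7O)c(OCc9ccccc9)c2c(c([C@@H]3c4ccc(OCc9ccccc9)cc4O[C@H](c6ccc(OCc9ccccc9)c(OCc9ccccc9)c6)[C@H]3OCc9ccccc9)c1OCc9ccccc9)O[C@H](c6ccc(OCc9ccccc9)c(OCc9ccccc9)c6)[C@@H](OCc9ccccc9)C2 | intermediate
26 | fisetinidol-(4α→6)-fisetinidol-(4α→6)-[fisetinidol-(4α→8)]-catechin (CNP0263622.1) | Oc1ccc2c(c1)O[C@H](c1ccc(O)c(O)c1)[C@@H](O)[C@@H]2c1cc2c(cc1O)O[C@H](c1ccc(O)c(O)c1)[C@@H](O)[C@@H]2c1c(O)c2c(c([C@@H]3c4ccc(O)cc4O[C@H](c4ccc(O)c(O)c4)[C@H]3O)c1O)O[C@H](c1ccc(O)c(O)c1)[C@@H](O)C2 | target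

**Step count**

Total: 19 steps. Longest linear sequence: 12 steps (steps 1–9, then 17, 18 and 19).

**Steps most likely to fail**

Step 17 (proposed new method). Four processes threaten it:
- the strongly stabilised quinone methide may react too slowly with the boryl alkene;
- the alkenyl group may transfer from boron with loss of the boron atom;
- a second phenol molecule may be captured, giving a triarylmethane;
- the catalyst may discriminate poorly between the two faces.

Step 12. The cation may be attacked from the wrong face (3,4-cis), through C6 of the catechin ring, or a second time, giving chain growth. The fallback sets out from 5 and 14 and controls the face by neighbouring-group participation. Diol 5 is acetylated (Ac2O, pyridine) to 3,4-di-O-acetyl-7,3',4'-tri-O-benzyl-flavan-3,4-diol F1. Ionisation of the 4-acetate with TMSOTf in the presence of 14 gives an acetoxonium ion bridging C3 and C4. This can only be opened trans, which should give 3-O-acetyl-tri-O-benzylfisetinidol-(4α→8)-penta-O-benzylcatechin F2. Methanolysis (K2CO3, MeOH–THF) gives the 3-hydroxy biflavanoid F3. Benzylation (NaH, BnBr, DMF) returns to the route at 15.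

Step 14. The alkyllithium may deprotonate a benzylic ether methylene, leading to [1,2]-Wittig rearrangement, or the hindered aryllithium may be protonated before it meets DMF. The fallback sets out from 15 and avoids metalation. Vilsmeier–Haack formylation (POCl3, DMF, 0 °C → rt, then aqueous NaOAc) puts the formyl group directly on C6 of the catechin ring, the most electron-rich free position. It returns to the route at 17 without a new isolated compound.

**Further compounds**

F1 | step 12 | 3,4-di-O-acetyl-7,3',4'-tri-O-benzyl-flavan-3,4-diol (2,3-trans-3,4-trans) | CC(=O)O[C@@H]1c2ccc(OCc3ccccc3)cc2O[C@H](c2ccc(OCc3ccccc3)c(OCc3ccccc3)c2)[C@H]1OC(C)=O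
F2 | step 12 | 3-O-acetyl-tri-O-benzylfisetinidol-(4α→8)-penta-O-benzylcatechin | c1c(OCc9ccccc9)c2c(c([C@@H]3c4ccc(OCc9ccccc9)cc4O[C@H](c6ccc(OCc9ccccc9)c(OCc9ccccc9)c6)[C@H]3OC(C)=O)c1OCc9ccccc9)O[C@H](c6ccc(OCc9ccccc9)c(OCc9ccccc9)c6)[C@@H](OCc9ccccc9)C2
F3 | step 12 | 7,3',4'-tri-O-benzylfisetinidol-(4α→8)-penta-O-benzylcatechin (free 3-hydroxyl on unit D) | c1c(OCc9ccccc9)c2c(c([C@@H]3c4ccc(OCc9ccccc9)cc4O[C@H](c6ccc(OCc9ccccc9)c(OCc9ccccc9)c6)[C@H]3O)c1OCc9ccccc9)O[C@H](c6ccc(OCc9ccccc9)c(OCc9ccccc9)c6)[C@@H](OCc9ccccc9)C2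
F0 | step 14 | none | none
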